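**Retrosynthetic overview**

1. Feature: ring C of the flavanone (O1–C2–C3–C4–C4a–C8a) is read as the heterodiene O1=C8a–C4a=C4 of ring A, with an oxygen on C4, joined to the two-carbon unit C2=C3 that carries ring B.
2. Late disconnection: the C4 ketone and the 5,7-phenols come from a (2S)-4-methoxy-5,7-bis(silyloxy)flavan by ether hydrolysis, oxidation and buffered desilylation.
3. Key disconnection: O1–C2 and C3–C4 are formed from the methoxy ortho-quinone methide (oxocarbenium ion) of the ring A salicylaldehyde dimethyl acetal and the ring B styrene, with a chiral phosphoric acid setting C2 as (S).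
4. Ring A aldehyde from phloroglucinol: bis-silylation, tert-prenyl ether Claisen rearrangement (C8 prenyl), magnesium-mediated ortho-formylation. Ring B styrene from 4-hydroxybenzaldehyde: tert-prenyl ether Claisen rearrangement, propargyl ether cyclisation to the chromene, Wittig methylenation. All three propargyl ethers are made with one reagent, 3-chloro-3-methylbut-1-yne, prepared once from 2-methylbut-3-yn-2-ol.
5. Ring order: the chromene pyran ring on ring B first (step 11), then pyran ring C in the key step; rings A and B are bought as arenes.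

Key step: step 13

Assumption: the sense of induction of the phosphoric acid cannot be predicted, so whichever catalyst enantiomer leads to the (2S) series is taken; 18 is drawn as the cation, its counter-anion being the phosphate of the catalyst.

**Route**

Step 1
Reactants: 1 phloroglucinol
Product: 2 3,5-bis(tert-butyldimethylsilyloxy)phenol
Conditions: TBSCl (2.0 equiv), imidazole, DMF, 0 → 23 °C
Reagents that add atoms: tert-butyldimethylsilyl chloride, CC(C)(C)[Si](C)(C)Cl
Why: Statistical silyl ether formation on three equivalent phenols should give the bis-silyl ether as the main component at two equivalents of chloride, separable by chromatography from the mono- and tris-silyl ethers, which can be recycled.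

Step 2
Reactants: 3 2-methylbut-3-yn-2-ol
Product: 4 3-chloro-3-methylbut-1-yne
Conditions: conc. aq. HCl, CaCl2, CuCl (cat.), Cu powder (cat.), 0 → 20 °C; organic layer dried and distilled
Reagents that add atoms: hydrogen chloride, Cl
Why: SN1 substitution of the tertiary propargylic alcohol through the stabilised propargylic cation gives the tertiary chloride, a distillable liquid that is made once and stored cold for the three etherifications of the route.

Step 3
Reactants: 2 3,5-bis(tert-butyldimethylsilyloxy)phenol; 4 3-chloro-3-methylbut-1-yne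
Product: 5 1,3-bis(tert-butyldimethylsilyloxy)-5-(2-methylbut-3-yn-2-yloxy)benzene
Conditions: 4 (1.3 equiv), DBU (1.5 equiv), CuCl2 (cat.), anhydrous MeCN, 0 °C
Reagents that add atoms: none
Why: Copper-catalysed propargylic etherification of a phenol with a tertiary propargylic chloride forms the hindered aryl ether at oxygen under mild base at low temperature, and the anhydrous medium, which holds no alcohol or water, should spare the aryl silyl ethers.

Step 4
Reactants: 5 1,3-bis(tert-butyldimethylsilyloxy)-5-(2-methylbut-3-yn-2-yloxy)benzene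
Product: 6 1,3-bis(tert-butyldimethylsilyloxy)-5-(2-methylbut-3-en-2-yloxy)benzene
Conditions: H2 (1 atm), Pd/CaCO3 poisoned with Pb(OAc)2 (Lindlar catalyst), quinoline, EtOAc, 23 °C
Reagents that add atoms: none
Why: Lindlar semi-hydrogenation of a terminal alkyne stops at the alkene and leaves aryl silyl ethers untouched.

Step 5
Reactants: 6 1,3-bis(tert-butyldimethylsilyloxy)-5-(2-methylbut-3-en-2-yloxy)benzene
Product: 7 3,5-bis(tert-butyldimethylsilyloxy)-2-(3-methylbut-2-enyl)phenol
Conditions: PhMe, 110 °C
Reagents that add atoms: none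
Why: Aromatic Claisen rearrangement of the 1,1-dimethylallyl ether delivers the linear prenyl group to an ortho carbon, and the two ortho carbons are equivalent by symmetry, so a single product is expected.

Step 6
Reactants: 7 3,5-bis(tert-butyldimethylsilyloxy)-2-(3-methylbut-2-enyl)phenol
Product: 9 4,6-bis(tert-butyldimethylsilyloxy)-2-hydroxy-3-(3-methylbut-2-enyl)benzaldehyde, via salicyl alcohol 8 (not isolated)
Conditions: MgCl2, Et3N, (CH2O)n, THF, reflux
Reagents that add atoms: paraformaldehyde (as formaldehyde), C=O
Why: Magnesium-mediated ortho-formylation (Casnati–Skattebøl type) delivers formaldehyde from the magnesium phenoxide to the only free ortho carbon, and the salicyl alcohol 8 is oxidised in the flask by hydride transfer to a second formaldehyde.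

Step 7
Reactants: 10 4-hydroxybenzaldehyde; 4 3-chloro-3-methylbut-1-yne
Product: 11 4-(2-methylbut-3-yn-2-yloxy)benzaldehyde
Conditions: 4 (1.3 equiv), DBU (1.5 equiv), CuCl2 (cat.), MeCN, 0 °C
Reagents that add atoms: none
Why: Copper-catalysed propargylic etherification works well on acidic, electron-poor phenols and leaves the aldehyde alone.

Step 8
Reactants: 11 4-(2-methylbut-3-yn-2-yloxy)benzaldehyde
Product: 12 4-(2-methylbut-3-en-2-yloxy)benzaldehyde
Conditions: H2 (1 atm), Pd/CaCO3 poisoned with Pb(OAc)2 (Lindlar catalyst), quinoline, EtOAc, 23 °C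
Reagents that add atoms: none
Why: Lindlar semi-hydrogenation reduces only the terminal alkyne, the aryl aldehyde being inert under these conditions.

Step 9
Reactants: 12 4-(2-methylbut-3-en-2-yloxy)benzaldehyde
Product: 13 4-hydroxy-3-(3-methylbut-2-enyl)benzaldehyde
Conditions: xylenes, 140 °C
Reagents that add atoms: none
Why: Aromatic Claisen rearrangement of the tert-prenyl ether places the prenyl group on one of the two equivalent ortho carbons, the para position being blocked by the formyl group.

Step 10
Reactants: 13 4-hydroxy-3-(3-methylbut-2-enyl)benzaldehyde; 4 3-chloro-3-methylbut-1-yne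
Product: 14 4-(2-methylbut-3-yn-2-yloxy)-3-(3-methylbut-2-enyl)benzaldehyde
Conditions: 4 (1.5 equiv), DBU (1.7 equiv), CuCl2 (cat.), MeCN, 0 → 23 °C
Reagents that add atoms: none
Why: The same copper-catalysed propargylic etherification tolerates an ortho substituent on the phenol and does not touch the prenyl alkene.

Step 11
Reactants: 14 4-(2-methylbut-3-yn-2-yloxy)-3-(3-methylbut-2-enyl)benzaldehyde
Product: 15 2,2-dimethyl-8-(3-methylbut-2-enyl)-2H-chromene-6-carbaldehyde
Conditions: N,N-diethylaniline, 190 °C
Reagents that add atoms: none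
Why: Thermal aryl propargyl ether rearrangement (propargyl Claisen shift to the free ortho carbon, 1,5-hydrogen shift and oxa-6π electrocyclisation) closes the 2,2-dimethylchromene, and the prenyl group blocks the other ortho carbon, which fixes the regiochemistry.

Step 12
Reactants: 15 2,2-dimethyl-8-(3-methylbut-2-enyl)-2H-chromene-6-carbaldehyde
Product: 16 6-ethenyl-2,2-dimethyl-8-(3-methylbut-2-enyl)-2H-chromene
Conditions: Ph3PCH3Br, KOtBu, THF, 0 → 23 °C
Reagents that add atoms: methyltriphenylphosphonium bromide, C[P+](c1ccccc1)(c1ccccc1)c1ccccc1.[Br-]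
Why: Wittig methylenation of a non-enolisable aryl aldehyde is reliable, and the styrene is to be stored cold over BHT and used promptly.

Step 13
Reactants: 9 4,6-bis(tert-butyldimethylsilyloxy)-2-hydroxy-3-(3-methylbut-2-enyl)benzaldehyde; 16 6-ethenyl-2,2-dimethyl-8-(3-methylbut-2-enyl)-2H-chromene
Product: 19 (2S)-5,7-bis(tert-butyldimethylsilyloxy)-2-[2,2-dimethyl-8-(3-methylbut-2-enyl)-2H-chromen-6-yl]-4-methoxy-8-(3-methylbut-2-enyl)chromane (both C4 epimers), via dimethyl acetal 17 (not isolated), via oxocarbenium ion 18 (not isolated)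
Conditions: 9, HC(OMe)3 (1.2 equiv), 3,3'-bis(2,4,6-triisopropylphenyl)-1,1'-binaphthyl-2,2'-diyl hydrogen phosphate (C50H57O4P, 10 mol %, enantiomer chosen for the 2S configuration of 19), PhMe, 23 °C; volatiles removed in vacuo; PhMe, 5 Å MS, −40 °C, slow addition of 16 (1.3 equiv); Et3N quench
Reagents that add atoms: trimethyl orthoformate, COC(OC)OC
Why: Proposed new method: the phosphoric acid first mediates acetal formation from 9 and the orthoformate and then ionises 17 to the hydrogen-bonded ion pair 18, the O-protonated 4-methoxy ortho-quinone methide of ring A; the CH2 terminus of the vinyl group of 16 bonds to C4 and the phenol oxygen captures the developing para-alkoxybenzyl cation at C2, as an asynchronous inverse-demand hetero-Diels–Alder reaction or a Prins addition followed by ring closure, which forms C3–C4 and O1–C2. The closest known reaction types are the achiral acid-promoted union of salicylaldehydes, orthoformates and styrenes to racemic 4-alkoxyflavans and chiral phosphoric acid-catalysed [4+2] cycloadditions of ortho-quinone methides with electron-rich alkenes; their combination on an alkoxy ortho-quinone methide and a styrene without a second binding group has not been shown. Ring C closes in the concerted suprafacial [4+2] mode or, in the stepwise limit, by 6-exo-trig capture of the benzylic cation (its quinoid π bond lying outside the new ring) by O1. The (S) centre at C2 is controlled by the chiral phosphate, which is bound to the phenol O–H and the oxocarbenium C–H of 18 and shields one face of the cation, acting together with the endo placement of the electron-rich aryl group over the cationic heterodiene, so that face selection and endo/exo selection must both be high, whereas the E/Z geometry of the C=OMe unit and any later reionisation at C4 affect only the C4 centre, which is uncontrolled and removed in step 15. O1 bonds to the benzylic carbon because that carbon carries the positive charge, and the vinyl group outcompetes the two prenyl alkenes and the chromene C3=C4 bond because it is para to the chromene oxygen and unsubstituted at its terminus, while the chromene alkene is shielded by the adjacent gem-dimethyl carbon. Low temperature, slow addition of 16 and removal of methanol before the addition are meant to suppress styrene oligomerisation and scrambling of C2 by reversible opening of the O1–C2 bond.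

Step 14
Reactants: 19 (2S)-5,7-bis(tert-butyldimethylsilyloxy)-2-[2,2-dimethyl-8-(3-methylbut-2-enyl)-2H-chromen-6-yl]-4-methoxy-8-(3-methylbut-2-enyl)chromane (both C4 epimers)
Product: 20 (2S)-5,7-bis(tert-butyldimethylsilyloxy)-2-[2,2-dimethyl-8-(3-methylbut-2-enyl)-2H-chromen-6-yl]-8-(3-methylbut-2-enyl)chroman-4-ol (both C4 epimers)
Conditions: pyridinium p-toluenesulfonate (0.2 equiv), THF/H2O (5:1), 23 °C; crude product used directly
Reagents that add atoms: water, O
Why: SN1 solvolysis of the benzylic methyl ether should be easy because the C4 cation is stabilised by O1 and the 5- and 7-silyloxy groups, water captures it, C2 is not involved, and the weakly acidic medium should spare the aryl silyl ethers, the prenyl groups and the chromene.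

Step 15
Reactants: 20 (2S)-5,7-bis(tert-butyldimethylsilyloxy)-2-[2,2-dimethyl-8-(3-methylbut-2-enyl)-2H-chromen-6-yl]-8-(3-methylbut-2-enyl)chroman-4-ol (both C4 epimers)
Product: 21 (2S)-5,7-bis(tert-butyldimethylsilyloxy)-2-[2,2-dimethyl-8-(3-methylbut-2-enyl)-2H-chromen-6-yl]-8-(3-methylbut-2-enyl)chroman-4-one
Conditions: Dess–Martin periodinane, pyridine, CH2Cl2, 0 → 23 °C
Reagents that add atoms: none
Why: Dess–Martin oxidation of the secondary benzylic alcohol converges both C4 epimers on one ketone, and the buffered, non-basic medium avoids enolisation and opening of ring C, so C2 should stay intact.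

Step 16
Reactants: 21 (2S)-5,7-bis(tert-butyldimethylsilyloxy)-2-[2,2-dimethyl-8-(3-methylbut-2-enyl)-2H-chromen-6-yl]-8-(3-methylbut-2-enyl)chroman-4-one
Product: 22 maackiaflavanone B, (2S)-5,7-dihydroxy-2-[2,2-dimethyl-8-(3-methylbut-2-enyl)-2H-chromen-6-yl]-8-(3-methylbut-2-enyl)chroman-4-one
Conditions: Bu4NF (2.4 equiv), AcOH (2.4 equiv), THF, 0 °C
Reagents that add atoms: none
Why: Fluoride cleavage of the two aryl silyl ethers is buffered with acetic acid so that no phenoxide- or enolate-triggered retro-oxa-Michael opening to the chalcone can racemise C2.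

**Compound list**

1 | phloroglucinol | Oc1cc(O)cc(O)c1 | starting material
2 | 3,5-bis(tert-butyldimethylsilyloxy)phenol | Oc1cc(O[Si](C)(C)C(C)(C)C)cc(O[Si](C)(C)C(C)(C)C)c1 | intermediate
3 | 2-methylbut-3-yn-2-ol | CC(C)(O)C#C | starting material
4 | 3-chloro-3-methylbut-1-yne | CC(C)(Cl)C#C | intermediate
5 | 1,3-bis(tert-butyldimethylsilyloxy)-5-(2-methylbut-3-yn-2-yloxy)benzene | C#CC(C)(C)Oc1cc(O[Si](C)(C)C(C)(C)C)cc(O[Si](C)(C)C(C)(C)C)c1 | intermediate
6 | 1,3-bis(tert-butyldimethylsilyloxy)-5-(2-methylbut-3-en-2-yloxy)benzene | C=CC(C)(C)Oc1cc(O[Si](C)(C)C(C)(C)C)cc(O[Si](C)(C)C(C)(C)C)c1 | intermediate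
7 | 3,5-bis(tert-butyldimethylsilyloxy)-2-(3-methylbut-2-enyl)phenol | CC(C)=CCc1c(O)cc(O[Si](C)(C)C(C)(C)C)cc1O[Si](C)(C)C(C)(C)C | intermediate
8 | 3,5-bis(tert-butyldimethylsilyloxy)-2-(hydroxymethyl)-6-(3-methylbut-2-enyl)phenol (present as its magnesium phenoxide) | OCc1c(O)c(CC=C(C)C)c(O[Si](C)(C)C(C)(C)C)cc1O[Si](C)(C)C(C)(C)C | intermediate
9 | 4,6-bis(tert-butyldimethylsilyloxy)-2-hydroxy-3-(3-methylbut-2-enyl)benzaldehyde | O=Cc1c(O)c(CC=C(C)C)c(O[Si](C)(C)C(C)(C)C)cc1O[Si](C)(C)C(C)(C)C | intermediate
10 | 4-hydroxybenzaldehyde | O=Cc1ccc(O)cc1 | starting material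
11 | 4-(2-methylbut-3-yn-2-yloxy)benzaldehyde | C#CC(C)(C)Oc1ccc(C=O)cc1 | intermediate
12 | 4-(2-methylbut-3-en-2-yloxy)benzaldehyde | C=CC(C)(C)Oc1ccc(C=O)cc1 | intermediate
13 | 4-hydroxy-3-(3-methylbut-2-enyl)benzaldehyde | CC(C)=CCc1cc(C=O)ccc1O | intermediate
14 | 4-(2-methylbut-3-yn-2-yloxy)-3-(3-methylbut-2-enyl)benzaldehyde | C#CC(C)(C)Oc1ccc(C=O)cc1CC=C(C)C | intermediate
15 | 2,2-dimethyl-8-(3-methylbut-2-enyl)-2H-chromene-6-carbaldehyde | CC(C)=CCc1cc(C=O)cc2c1OC(C)(C)C=C2 | intermediate
16 | 6-ethenyl-2,2-dimethyl-8-(3-methylbut-2-enyl)-2H-chromene | C=Cc1cc(CC=C(C)C)c2OC(C)(C)C=Cc2c1 | intermediate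
17 | 3,5-bis(tert-butyldimethylsilyloxy)-2-(dimethoxymethyl)-6-(3-methylbut-2-enyl)phenol | COC(OC)c1c(O)c(CC=C(C)C)c(O[Si](C)(C)C(C)(C)C)cc1O[Si](C)(C)C(C)(C)C | intermediate
18 | [2,4-bis(tert-butyldimethylsilyloxy)-6-hydroxy-5-(3-methylbut-2-enyl)phenyl]methylidene(methyl)oxonium, ion pair with the catalyst phosphate | C[O+]=Cc1c(O)c(CC=C(C)C)c(O[Si](C)(C)C(C)(C)C)cc1O[Si](C)(C)C(C)(C)C | intermediate
19 | (2S)-5,7-bis(tert-butyldimethylsilyloxy)-2-[2,2-dimethyl-8-(3-methylbut-2-enyl)-2H-chromen-6-yl]-4-methoxy-8-(3-methylbut-2-enyl)chromane, C4 unspecified | CC(C)=CCc1cc([C@@H]2CC(OC)c3c(O[Si](C)(C)C(C)(C)C)cc(O[Si](C)(C)C(C)(C)C)c(CC=C(C)C)c3O2)cc2c1OC(C)(C)C=C2 | intermediate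
20 | (2S)-5,7-bis(tert-butyldimethylsilyloxy)-2-[2,2-dimethyl-8-(3-methylbut-2-enyl)-2H-chromen-6-yl]-8-(3-methylbut-2-enyl)chroman-4-ol, C4 unspecified | CC(C)=CCc1cc([C@@H]2CC(O)c3c(O[Si](C)(C)C(C)(C)C)cc(O[Si](C)(C)C(C)(C)C)c(CC=C(C)C)c3O2)cc2c1OC(C)(C)C=C2 | intermediate
21 | (2S)-5,7-bis(tert-butyldimethylsilyloxy)-2-[2,2-dimethyl-8-(3-methylbut-2-enyl)-2H-chromen-6-yl]-8-(3-methylbut-2-enyl)chroman-4-one | CC(C)=CCc1cc([C@@H]2CC(=O)c3c(O[Si](C)(C)C(C)(C)C)cc(O[Si](C)(C)C(C)(C)C)c(CC=C(C)C)c3O2)cc2c1OC(C)(C)C=C2 | intermediate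
22 | maackiaflavanone B | CC(C)=CCc1cc([C@@H]2CC(=O)c3c(O)cc(O)c(CC=C(C)C)c3O2)cc2c1OC(C)(C)C=C2 | target

**Step count and risks**

Total step count: 16. Longest linear sequence: 11 steps, counted from 2-methylbut-3-yn-2-ol through the ring B branch (step 2, then steps 7–16); counted from 4-hydroxybenzaldehyde it is 10 steps (steps 7–16). The ring A branch is steps 1 and 3–6.

Steps most likely to fail:

1. Step 13 (the step that carries the new method). The ion pair may be too loose for the phosphate to tell the faces of the cation apart, or endo/exo selection may be poor, so that C2 forms with low enantiomeric purity; acid-induced oligomerisation of the styrene may also consume 16. Fallback by known chemistry: from 9 and 16 the same three-component cycloaddition is run with an achiral acid ((PhO)2P(O)OH, HC(OMe)3, CH2Cl2, −20 °C), the known racemic reaction type, to give the racemic 4-methoxyflavan F1. Hydrolysis as in step 14 gives the racemic flavan-4-ol F2, and Dess–Martin oxidation as in step 15 gives the racemic bis-silyl flavanone F3. Preparative HPLC on a cellulose tris(3,5-dimethylphenylcarbamate) phase then separates the enantiomers and returns the (2S)-isomer to the route at 21.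

2. Step 14. The C4 cation may lose H3 to give the flav-3-ene or be captured by an electron-rich arene in place of water, and the flavan-4-ol may ionise again on silica. Fallback: from 19, DDQ in CH2Cl2/pH 7 buffer at 0 °C abstracts the C4 hydride of the electron-rich benzylic methyl ether, and water converts the resulting methoxycarbenium ion into the ketone. This oxidative ether cleavage gives 21 directly and bypasses 20.

3. Step 6. Silyl groups may be lost or exchanged under the hot amine/magnesium alkoxide conditions, and the hydride transfer that converts 8 into 9 may stall. Fallback: the formyl group is carried from the start. From 1, Vilsmeier–Haack formylation (POCl3, DMF, then water) gives 2,4,6-trihydroxybenzaldehyde F4. TBSCl (2 equiv)/imidazole silylates the para and one ortho phenol, the remaining ortho phenol being deactivated by its hydrogen bond to the aldehyde, and gives 4,6-bis(tert-butyldimethylsilyloxy)-2-hydroxybenzaldehyde F5. Copper-catalysed etherification with 4 as in step 3 gives the propargyl ether F6, and Lindlar reduction gives the tert-prenyl ether F7. Claisen rearrangement in toluene at 110 °C, which can only reach the free ortho carbon C3, returns to the route at 9.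

**Further compounds**

F1 | step 13 | racemic 5,7-bis(tert-butyldimethylsilyloxy)-2-[2,2-dimethyl-8-(3-methylbut-2-enyl)-2H-chromen-6-yl]-4-methoxy-8-(3-methylbut-2-enyl)chromane | CC(C)=CCc1cc(C2CC(OC)c3c(O[Si](C)(C)C(C)(C)C)cc(O[Si](C)(C)C(C)(C)C)c(CC=C(C)C)c3O2)cc2c1OC(C)(C)C=C2
F2 | step 13 | racemic 5,7-bis(tert-butyldimethylsilyloxy)-2-[2,2-dimethyl-8-(3-methylbut-2-enyl)-2H-chromen-6-yl]-8-(3-methylbut-2-enyl)chroman-4-ol | CC(C)=CCc1cc(C2CC(O)c3c(O[Si](C)(C)C(C)(C)C)cc(O[Si](C)(C)C(C)(C)C)c(CC=C(C)C)c3O2)cc2c1OC(C)(C)C=C2
F3 | step 13 | racemic 5,7-bis(tert-butyldimethylsilyloxy)-2-[2,2-dimethyl-8-(3-methylbut-2-enyl)-2H-chromen-6-yl]-8-(3-methylbut-2-enyl)chroman-4-one | CC(C)=CCc1cc(C2CC(=O)c3c(O[Si](C)(C)C(C)(C)C)cc(O[Si](C)(C)C(C)(C)C)c(CC=C(C)C)c3O2)cc2c1OC(C)(C)C=C2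
F0 | step 14 | none | none
F4 | step 6 | 2,4,6-trihydroxybenzaldehyde | O=Cc1c(O)cc(O)cc1O
F5 | step 6 | 4,6-bis(tert-butyldimethylsilyloxy)-2-hydroxybenzaldehyde | O=Cc1c(O)cc(O[Si](C)(C)C(C)(C)C)cc1O[Si](C)(C)C(C)(C)C
F6 | step 6 | 2,4-bis(tert-butyldimethylsilyloxy)-6-(2-methylbut-3-yn-2-yloxy)benzaldehyde | C#CC(C)(C)Oc1cc(O[Si](C)(C)C(C)(C)C)cc(O[Si](C)(C)C(C)(C)C)c1C=O
F7 | step 6 | 2,4-bis(tert-butyldimethylsilyloxy)-6-(2-methylbut-3-en-2-yloxy)benzaldehyde | C=CC(C)(C)Oc1cc(O[Si](C)(C)C(C)(C)C)cc(O[Si](C)(C)C(C)(C)C)c1C=O
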